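**Retrosynthetic overview**
1. The target is the head-to-head, syn [2+2] dimer of an (E)-3-(pyranonyl)but-2-enoic acid. It is released by saponifying a cyclic naphthalene-1,8-diyl diester; the cyclobutane comes from a template-directed [2+2] photocycloaddition of the two tethered enoate arms.
2. The monomer acid comes from dehydration and tert-butyl ester cleavage of an α-hydroxy ester. Its key C–C bond (between the future methyl-bearing and carboxyl-bearing ring carbons) is made by an intermolecular vinylogous aldol addition of lithiated 6-ethyl-4-methoxy-3-methyl-2-pyranone to tert-butyl glyoxylate.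
3. The 6-ethylpyranone comes from O-methylation and lactonisation of a 3,5-diketo ester, itself made by crossed Claisen acylation of the ethyl 2-methylacetoacetate dianion with a propionyl Weinreb amide.
4. Ring order: pyranone ring first (steps 1–3), cyclobutane last (step 9), where all four stereocentres are set in one event.

Assumption: the given descriptors define the (1R,2S,3R,4S) isomer, which is meso (mirror plane bisecting the C1–C2 and C3–C4 bonds), so there is no enantiomer to select and only relative configuration must be controlled.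

**Route**

Step 1
Reactants: 1 ethyl 2-methylacetoacetate (ethyl 2-methyl-3-oxobutanoate, racemic); 2 N-methoxy-N-methylpropanamide
Product: 4 ethyl 2-methyl-3,5-dioxoheptanoate, via dilithium dienolate of ethyl 2-methylacetoacetate 3 (not isolated)
Conditions: LiN(iPr)2 (2.1 equiv), THF, −78 → 0 °C; then 2 (0.9 equiv), 0 °C, 1 h; aq. HCl
Reagents that add atoms: none
Why: The terminal (γ) carbanion of the β-keto ester dianion is its most nucleophilic site and acylates the Weinreb amide once through a stable chelated tetrahedral adduct (crossed Claisen-type condensation, Huckin–Weiler dianion acylation); the only stereocentre (C2) becomes sp2 in step 2.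

Step 2
Reactants: 4 ethyl 2-methyl-3,5-dioxoheptanoate
Product: 5 6-ethyl-4-hydroxy-3-methyl-2H-pyran-2-one
Conditions: DBU (1.2 equiv), toluene, 80 °C, 3 h; aq. HCl
Reagents that add atoms: none
Why: Base-mediated enol lactonisation (intramolecular transesterification of the C5 enolate oxygen onto the ethyl ester) closes the 4-hydroxy-2-pyranone with loss of ethanol, the standard fate of 3,5-diketo esters.

Step 3
Reactants: 5 6-ethyl-4-hydroxy-3-methyl-2H-pyran-2-one
Product: 6 6-ethyl-4-methoxy-3-methyl-2H-pyran-2-one
Conditions: Me2SO4 (1.2 equiv), K2CO3 (1.5 equiv), acetone, reflux; chromatography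
Reagents that add atoms: dimethyl sulfate, COS(=O)(=O)OC
Why: Williamson-type O-methylation of the vinylogous acid with Me2SO4/K2CO3 gives the 4-methoxy-2-pyranone as the major regioisomer; the minor 2-methoxy-4-pyranone is removed by chromatography.

Step 4
Reactants: 7 tert-butyl acrylate
Product: 9 tert-butyl glyoxylate (tert-butyl 2-oxoacetate), via tert-butyl 1,2,4-trioxolane-3-carboxylate 8 (not isolated)
Conditions: O3, CH2Cl2, −78 °C; then Me2S, −78 °C → rt; distil from P2O5 just before use
Reagents that add atoms: ozone, [O-][O+]=O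
Why: Ozonolysis of the terminal alkene with reductive work-up cleaves it to the monomeric glyoxylate and volatile formaldehyde, and the tert-butyl ester is inert to these conditions.

Step 5 (key step)
Reactants: 6 6-ethyl-4-methoxy-3-methyl-2H-pyran-2-one; 9 tert-butyl glyoxylate
Product: 11 tert-butyl 2-hydroxy-3-(4-methoxy-3-methyl-2-oxo-2H-pyran-6-yl)butanoate (racemic diastereomer mixture), via lithium 6-ethylidene-4-methoxy-3-methyl-6H-pyran-2-olate 10 (not isolated)
Conditions: LiN(iPr)2 (1.1 equiv), THF, −78 °C, 30 min; then 9 (1.5 equiv), −78 °C, 30 min; AcOH quench at −78 °C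
Reagents that add atoms: none
Why: Deprotonation of the ring-attached CH2 (the only acidic site, C3 being blocked by methyl) gives an extended enolate that adds through its exocyclic carbon to the non-enolisable, highly electrophilic aldehyde (intermolecular vinylogous aldol addition); the two new stereocentres form unselectively and are both erased in step 6.

Step 6
Reactants: 11 tert-butyl 2-hydroxy-3-(4-methoxy-3-methyl-2-oxo-2H-pyran-6-yl)butanoate
Product: 13 tert-butyl (2E)-3-(4-methoxy-3-methyl-2-oxo-2H-pyran-6-yl)but-2-enoate, via 2-mesyloxy butanoate 12 (not isolated)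
Conditions: MsCl (1.5 equiv), Et3N (2 equiv), CH2Cl2, 0 °C; then DBU (2.5 equiv), 0 °C → rt; chromatography
Reagents that add atoms: none
Why: Mesylation followed by E1cB elimination (the C3–H is acidified by the pyranone) gives the doubly conjugated alkene, with the thermodynamically preferred E geometry (pyranone trans to the ester) as major isomer; any Z isomer is removed by chromatography.

Step 7
Reactants: 13 tert-butyl (2E)-3-(4-methoxy-3-methyl-2-oxo-2H-pyran-6-yl)but-2-enoate
Product: 14 (2E)-3-(4-methoxy-3-methyl-2-oxo-2H-pyran-6-yl)but-2-enoic acid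
Conditions: CF3CO2H/CH2Cl2 (1:3), rt, 2 h; recrystallise
Reagents that add atoms: none
Why: Acidolysis of the tert-butyl ester (loss of isobutene) frees the acid without base, so the pyranone and the E alkene are untouched.

Step 8
Reactants: 14 (2E)-3-(4-methoxy-3-methyl-2-oxo-2H-pyran-6-yl)but-2-enoic acid (2.2 equiv); 15 naphthalene-1,8-diol
Product: 17 naphthalene-1,8-diyl bis[(2E)-3-(4-methoxy-3-methyl-2-oxo-2H-pyran-6-yl)but-2-enoate], via 8-hydroxynaphthalen-1-yl monoester 16 (not isolated)
Conditions: EDC·HCl (2.6 equiv), 4-(dimethylamino)pyridine (0.3 equiv), CH2Cl2, 0 °C → rt, dark; recrystallise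
Reagents that add atoms: none
Why: Steglich esterification acylates both peri-hydroxyls under near-neutral conditions, with low temperature and sub-stoichiometric acyl-transfer catalyst to limit deconjugation of the β-methyl enoate.

Step 9
Reactants: 17 naphthalene-1,8-diyl bis[(2E)-3-(4-methoxy-3-methyl-2-oxo-2H-pyran-6-yl)but-2-enoate]
Product: 18 naphthalene-1,8-diyl (1R,2S,3R,4S)-3,4-bis(4-methoxy-3-methyl-2-oxo-2H-pyran-6-yl)-3,4-dimethylcyclobutane-1,2-dicarboxylate (meso cyclic diester)
Conditions: hν (365 nm LED), crystalline powder as a thin layer between Pyrex plates, rt, 24–48 h, sample turned periodically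
Reagents that add atoms: none
Why: The peri-diester template stacks the two enoate C=C bonds parallel and head-to-head within bonding distance, so a topochemical suprafacial [2+2] photocycloaddition keeps the E geometry of each arm and sets all four stereocentres at once (pyranonyls cis to each other, carboxyls cis to each other, each pyranonyl trans to its neighbouring carboxyl); 365 nm excites the pyranone-enoate and avoids photo-Fries reaction of the aryl ester.

Step 10
Reactants: 18 the meso cyclic diester
Product: 19 (1R,2S,3R,4S)-3,4-bis(4-methoxy-3-methyl-2-oxo-2H-pyran-6-yl)-3,4-dimethylcyclobutane-1,2-dicarboxylic acid (target, CNP0574758.1)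
Conditions: LiOH·H2O (3 equiv), THF/H2O (3:1), 0 °C, 1 h; then 1 M HCl to pH 2; NaHCO3 extraction to separate the diol
Reagents that add atoms: lithium hydroxide, [Li+].[OH-]
Why: Saponification of the activated aryl esters at 0 °C is expected to outpace both attack on the 4-methoxy-2-pyranone lactones and α-epimerisation, so the cis diacid is released with the configuration from step 9.

**Compound list**
1 | ethyl 2-methylacetoacetate (racemic) | CCOC(=O)C(C)C(C)=O | starting material
2 | N-methoxy-N-methylpropanamide | CCC(=O)N(C)OC | starting material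
3 | dilithium dienolate of ethyl 2-methylacetoacetate (not isolated) | [Li+].[Li+].C=C([O-])C(C)=C([O-])OCC | intermediate
4 | ethyl 2-methyl-3,5-dioxoheptanoate (racemic) | CCC(=O)CC(=O)C(C)C(=O)OCC | intermediate
5 | 6-ethyl-4-hydroxy-3-methyl-2H-pyran-2-one | CCc1cc(O)c(C)c(=O)o1 | intermediate
6 | 6-ethyl-4-methoxy-3-methyl-2H-pyran-2-one | CCc1cc(OC)c(C)c(=O)o1 | intermediate
7 | tert-butyl acrylate | C=CC(=O)OC(C)(C)C | starting material
8 | tert-butyl 1,2,4-trioxolane-3-carboxylate (secondary ozonide, not isolated) | CC(C)(C)OC(=O)C1OCOO1 | intermediate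
9 | tert-butyl glyoxylate | CC(C)(C)OC(=O)C=O | intermediate
10 | lithium 6-ethylidene-4-methoxy-3-methyl-6H-pyran-2-olate (not isolated) | [Li+].CC=C1C=C(OC)C(C)=C([O-])O1 | intermediate
11 | tert-butyl 2-hydroxy-3-(4-methoxy-3-methyl-2-oxo-2H-pyran-6-yl)butanoate (racemic diastereomer mixture) | COc1cc(C(C)C(O)C(=O)OC(C)(C)C)oc(=O)c1C | intermediate
12 | tert-butyl 3-(4-methoxy-3-methyl-2-oxo-2H-pyran-6-yl)-2-(methylsulfonyloxy)butanoate (not isolated) | COc1cc(C(C)C(OS(C)(=O)=O)C(=O)OC(C)(C)C)oc(=O)c1C | intermediate
13 | tert-butyl (2E)-3-(4-methoxy-3-methyl-2-oxo-2H-pyran-6-yl)but-2-enoate | COc1cc(/C(C)=C/C(=O)OC(C)(C)C)oc(=O)c1C | intermediate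
14 | (2E)-3-(4-methoxy-3-methyl-2-oxo-2H-pyran-6-yl)but-2-enoic acid | COc1cc(/C(C)=C/C(=O)O)oc(=O)c1C | intermediate
15 | naphthalene-1,8-diol | Oc1cccc2cccc(O)c12 | starting material
16 | 8-hydroxynaphthalen-1-yl (2E)-3-(4-methoxy-3-methyl-2-oxo-2H-pyran-6-yl)but-2-enoate (not isolated) | COc1cc(/C(C)=C/C(=O)Oc2cccc3cccc(O)c23)oc(=O)c1C | intermediate
17 | naphthalene-1,8-diyl bis[(2E)-3-(4-methoxy-3-methyl-2-oxo-2H-pyran-6-yl)but-2-enoate] | COc1cc(/C(C)=C/C(=O)Oc2cccc3cccc(OC(=O)/C=C(\C)c4cc(OC)c(C)c(=O)o4)c23)oc(=O)c1C | intermediate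
18 | naphthalene-1,8-diyl (1R,2S,3R,4S)-3,4-bis(4-methoxy-3-methyl-2-oxo-2H-pyran-6-yl)-3,4-dimethylcyclobutane-1,2-dicarboxylate (meso cyclic diester) | COc1cc([C@@]2(C)[C@H](C(=O)Oc3cccc4cccc(OC5=O)c34)[C@H]5[C@@]2(C)c2cc(OC)c(C)c(=O)o2)oc(=O)c1C | intermediate
19 | (1R,2S,3R,4S)-3,4-bis(4-methoxy-3-methyl-2-oxo-2H-pyran-6-yl)-3,4-dimethylcyclobutane-1,2-dicarboxylic acid (meso; pyranonyls on one face, methyls and carboxyls on the other) | COc1cc([C@@]2(C)[C@H](C(=O)O)[C@H](C(=O)O)[C@@]2(C)c2cc(OC)c(C)c(=O)o2)oc(=O)c1C | target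

**Step count and risks**

Total steps: 10. Longest linear sequence: 9 steps (1, 2, 3, 5, 6, 7, 8, 9, 10); step 4 is a one-step side branch.

Steps most likely to fail:

Step 5 (vinylogous aldol). Risks are incomplete or wrong-site metalation of 6, polymeric or wet glyoxylate, and retro-aldol on warming. The fallback sets out from 6 and comes back at 13. The ethyl group of 6 is oxidised with SeO2 (dioxane, 100 °C) to 6-acetyl-4-methoxy-3-methyl-2H-pyran-2-one F1. The lithium enolate of tert-butyl acetate F2 (from tert-butyl acetate and lithium diisopropylamide, THF, −78 °C) is then added to the ketone in a polarity-reversed intermolecular aldol addition, giving racemic tert-butyl 3-hydroxy-3-(4-methoxy-3-methyl-2-oxo-2H-pyran-6-yl)butanoate F3. Dehydration of F3 with the Burgess reagent (toluene, 60 °C), followed by DBU equilibration to the conjugated E isomer, gives 13.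

Step 9 (solid-state [2+2]). Risks are that the crystal of 17 adopts a non-stacked conformation, that the pyranone C5=C6 bonds react instead, or that closing two adjacent quaternary carbons is slow. The fallback sets out from 14 and comes back at 19, bypassing 17 and 18. Acid 14 is crystallised with 0.5 equiv ethane-1,2-diamine (EtOH) as the 2:1 salt ethane-1,2-diaminium bis[(2E)-3-(4-methoxy-3-methyl-2-oxo-2H-pyran-6-yl)but-2-enoate] F4, in which charge-assisted hydrogen bonding to the diammonium ion aligns the two carboxylates head-to-head. Irradiation of the crystals (365 nm) gives the ethane-1,2-diaminium salt of the meso cyclobutanedicarboxylate F5, and acidification with 1 M HCl liberates 19.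

Step 10 (template removal). Risks are hydroxide opening of the pyranone lactones and epimerisation of the cis diester before hydrolysis. The fallback sets out from 18 and comes back at 19. Compound 18 is transesterified with 4-methoxybenzyl alcohol (catalytic K2CO3, THF, 0 °C → rt, anhydrous) to bis(4-methoxybenzyl) (1R,2S,3R,4S)-3,4-bis(4-methoxy-3-methyl-2-oxo-2H-pyran-6-yl)-3,4-dimethylcyclobutane-1,2-dicarboxylate F6. The two benzylic esters are then cleaved by acidolysis (CF3CO2H, anisole, CH2Cl2, 0 °C) to give 19 without aqueous base.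

**Further compounds**
F1 | step 5 | 6-acetyl-4-methoxy-3-methyl-2H-pyran-2-one | CC(=O)c1cc(OC)c(C)c(=O)o1
F2 | step 5 | lithium enolate of tert-butyl acetate (lithium 1-tert-butoxyethen-1-olate) | [Li+].C=C([O-])OC(C)(C)C
F3 | step 5 | tert-butyl 3-hydroxy-3-(4-methoxy-3-methyl-2-oxo-2H-pyran-6-yl)butanoate (racemic) | COc1cc(C(C)(O)CC(=O)OC(C)(C)C)oc(=O)c1C
F4 | step 9 | ethane-1,2-diaminium bis[(2E)-3-(4-methoxy-3-methyl-2-oxo-2H-pyran-6-yl)but-2-enoate] | [NH3+]CC[NH3+].COc1cc(/C(C)=C/C(=O)[O-])oc(=O)c1C.COc1cc(/C(C)=C/C(=O)[O-])oc(=O)c1C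
F5 | step 9 | ethane-1,2-diaminium (1R,2S,3R,4S)-3,4-bis(4-methoxy-3-methyl-2-oxo-2H-pyran-6-yl)-3,4-dimethylcyclobutane-1,2-dicarboxylate | [NH3+]CC[NH3+].COc1cc([C@@]2(C)[C@H](C(=O)[O-])[C@H](C(=O)[O-])[C@@]2(C)c2cc(OC)c(C)c(=O)o2)oc(=O)c1C
F6 | step 10 | bis(4-methoxybenzyl) (1R,2S,3R,4S)-3,4-bis(4-methoxy-3-methyl-2-oxo-2H-pyran-6-yl)-3,4-dimethylcyclobutane-1,2-dicarboxylate | COc1cc([C@@]2(C)[C@H](C(=O)OCc3ccc(OC)cc3)[C@H](C(=O)OCc3ccc(OC)cc3)[C@@]2(C)c2cc(OC)c(C)c(=O)o2)oc(=O)c1C
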